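**Retrosynthetic overview**

- The strategy rests on the C1–C12 bond that joins pyrrole β-carbon C1 (ring B) to the β-carbon of cis-fused lactone D; C11, the oxygen-bearing γ-carbon of that lactone, carries the C10–C9 tether to the pyrrole. Cutting C1–C12 opens ring C to a C11-linked α-methylbutenolide and a C3-acylpyrrole.
- Lactone E is closed last from the C18 ketone and C21 ester by oxazaborolidine reduction and lactonisation, because a pyrrolylic lactone would not survive the acid of the key step.
- The butenolide comes from a C12 aldehyde by Z-selective olefination and lactonisation; the C3 keto ester comes from Vilsmeier–Haack acylation with an amide made from (S)-2-methylsuccinic acid (C20).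
- Ring A comes from ring-closing metathesis (C6=C7) and hydrogenation; C9 comes from iminium-catalysed Friedel–Crafts alkylation of N-allylpyrrole with an enal; C10 and C11 come from a proline-catalysed anti cross-aldol of butanal with 2,2-dimethoxyacetaldehyde.
- Ring order: B (pyrrole, bought), A, D (as butenolide), C (key step, which also saturates D), E.

Key step: step 15

Assumption: atom numbers follow the alkaloid numbering (ring A N4, C5–C9, C9a; ring B N4, C3, C2, C1, C9a; ring C C9, C10, C11, C12, C1, C9a; lactone D C11–O–C14–C13–C12; lactone E C18–C21); 2,2-dimethoxyacetaldehyde, the ylide and phosphonate reagents and both organocatalysts are taken as purchased.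

**Route**

Step 1
Reactants: 1 pyrrole
Product: 2 1-(prop-2-en-1-yl)-1H-pyrrole
Conditions: allyl bromide, KOH (powdered), DMSO, rt
Reagents that add atoms: allyl bromide, C=CCBr
Why: SN2 N-alkylation of the potassium pyrrolide, which in DMSO reacts on nitrogen and not on carbon.

Step 2
Reactants: 3 butanal; 4 2,2-dimethoxyacetaldehyde
Product: 6 (2E,4R,5R)-4-ethyl-5-hydroxy-6,6-dimethoxyhex-2-enal, via aldol adduct 5 (not isolated)
Conditions: L-proline (10 mol%), DMF, 4 °C, 3 added over 24 h to 4 (2 equiv); aqueous extraction; then Ph3P=CHCHO (1.2 equiv), CH2Cl2, rt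
Reagents that add atoms: (triphenylphosphoranylidene)acetaldehyde, O=CC=P(c1ccccc1)(c1ccccc1)c1ccccc1
Why: Proline-catalysed direct cross-aldol, in which the E-enamine of butanal adds to the non-enolisable acetal aldehyde through the carboxylic-acid-organised chair transition state and should give the anti adduct with C10 and C11 in the required sense (2S,3R in 5, which becomes 10R,11R once the priorities change), followed by Wittig olefination with the stabilised ylide to the E-enal before the β-hydroxy aldehyde can dehydrate.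

Step 3
Reactants: 6 (2E,4R,5R)-4-ethyl-5-hydroxy-6,6-dimethoxyhex-2-enal
Product: 7 (2E,4R,5R)-5-[(tert-butyldimethylsilyl)oxy]-4-ethyl-6,6-dimethoxyhex-2-enal
Conditions: TBSOTf, 2,6-lutidine, CH2Cl2, −78 °C
Reagents that add atoms: tert-butyldimethylsilyl trifluoromethanesulfonate, CC(C)(C)[Si](C)(C)OS(=O)(=O)C(F)(F)F
Why: Silyl triflate silylation of a hindered secondary alcohol, fast enough at −78 °C that the acetal and the enal are left alone.

Step 4
Reactants: 7 (2E,4R,5R)-5-[(tert-butyldimethylsilyl)oxy]-4-ethyl-6,6-dimethoxyhex-2-enal; 2 1-(prop-2-en-1-yl)-1H-pyrrole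
Product: 8 (3S,4R,5R)-5-[(tert-butyldimethylsilyl)oxy]-4-ethyl-6,6-dimethoxy-3-[1-(prop-2-en-1-yl)-1H-pyrrol-2-yl]hexanal
Conditions: 2 (3 equiv), (5S)-5-benzyl-2,2,3-trimethylimidazolidin-4-one·CF3CO2H (20 mol%), THF–H2O (95:5), −30 °C
Reagents that add atoms: none
Why: Iminium-catalysed Friedel–Crafts alkylation, in which the benzyl group of the (5S)-catalyst covers one face of the E-iminium ion of 7 so that pyrrole C2 adds to the open face of C9 and should set 9S under catalyst control, the cold, acid-buffered medium being chosen so that C10 is not reached through a dienamine.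

Step 5
Reactants: 8 (3S,4R,5R)-5-[(tert-butyldimethylsilyl)oxy]-4-ethyl-6,6-dimethoxy-3-[1-(prop-2-en-1-yl)-1H-pyrrol-2-yl]hexanal
Product: 9 2-[(4S,5R,6R)-6-[(tert-butyldimethylsilyl)oxy]-5-ethyl-7,7-dimethoxyhept-1-en-4-yl]-1-(prop-2-en-1-yl)-1H-pyrrole
Conditions: Ph3PCH3Br, KN(SiMe3)2, THF, 0 °C; then 8, −78 → 0 °C
Reagents that add atoms: methyltriphenylphosphonium bromide, C[P+](c1ccccc1)(c1ccccc1)c1ccccc1.[Br-]
Why: Wittig methylenation of an unhindered aldehyde that has no stereocentre at its α-carbon.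

Step 6
Reactants: 9 2-[(4S,5R,6R)-6-[(tert-butyldimethylsilyl)oxy]-5-ethyl-7,7-dimethoxyhept-1-en-4-yl]-1-(prop-2-en-1-yl)-1H-pyrrole
Product: 10 (9S)-9-[(3R,4R)-4-[(tert-butyldimethylsilyl)oxy]-5,5-dimethoxypentan-3-yl]-8,9-dihydro-5H-pyrrolo[1,2-a]azepine
Conditions: second-generation Grubbs catalyst (5 mol%), CH2Cl2 (5 mM), 40 °C
Reagents that add atoms: none
Why: Ring-closing metathesis of two monosubstituted alkenes closes seven-membered ring A at C6=C7 with loss of ethene, and the molecule holds no other alkene that could compete.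

Step 7
Reactants: 10 (9S)-9-[(3R,4R)-4-[(tert-butyldimethylsilyl)oxy]-5,5-dimethoxypentan-3-yl]-8,9-dihydro-5H-pyrrolo[1,2-a]azepine
Product: 11 (9S)-9-[(3R,4R)-4-[(tert-butyldimethylsilyl)oxy]-5,5-dimethoxypentan-3-yl]-6,7,8,9-tetrahydro-5H-pyrrolo[1,2-a]azepine
Conditions: H2 (1 atm), 10% Pd/C, EtOAc, rt
Reagents that add atoms: none
Why: Heterogeneous hydrogenation of the isolated cis-alkene, under which the pyrrole, acetal and silyl ether are not reduced.

Step 8
Reactants: 12 (S)-2-methylsuccinic acid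
Product: 13 (S)-3-methyldihydrofuran-2,5-dione
Conditions: AcCl, reflux; evaporate
Reagents that add atoms: none
Why: Cyclodehydration of a 1,4-diacid to the five-membered anhydride under acidic conditions that do not enolise C20.

Step 9
Reactants: 13 (S)-3-methyldihydrofuran-2,5-dione
Product: 14 (S)-4-(dimethylamino)-2-methyl-4-oxobutanoic acid
Conditions: Me2NH (2.2 equiv, 2 M in THF), THF, 0 °C; then 1 M HCl; recrystallise
Reagents that add atoms: dimethylamine, CNC
Why: Aminolysis of the unsymmetrical anhydride goes mainly at the less hindered carbonyl remote from the methyl group, which places the amide on the CH2 side (future C18) and leaves the acid on the carbon next to C20; the minor regioisomer is removed by crystallisation.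

Step 10
Reactants: 14 (S)-4-(dimethylamino)-2-methyl-4-oxobutanoic acid
Product: 15 methyl (S)-4-(dimethylamino)-2-methyl-4-oxobutanoate
Conditions: MeI, K2CO3, DMF, rt
Reagents that add atoms: iodomethane, CI
Why: SN2 O-methylation of the carboxylate with a base too weak to epimerise C20.

Step 11
Reactants: 15 methyl (S)-4-(dimethylamino)-2-methyl-4-oxobutanoate; 11 (9S)-9-[(3R,4R)-4-[(tert-butyldimethylsilyl)oxy]-5,5-dimethoxypentan-3-yl]-6,7,8,9-tetrahydro-5H-pyrrolo[1,2-a]azepine
Product: 18 methyl (2S)-4-[(9S)-9-[(3R,4R)-4-[(tert-butyldimethylsilyl)oxy]-5,5-dimethoxypentan-3-yl]-6,7,8,9-tetrahydro-5H-pyrrolo[1,2-a]azepin-3-yl]-2-methyl-4-oxobutanoate, via chloroiminium salt 16 (not isolated), via ketiminium salt 17 (not isolated)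
Conditions: 15, POCl3, (CH2Cl)2, rt; then 11, 2,6-di-tert-butyl-4-methylpyridine, 0 °C → rt; then aq. NaOAc, 40 °C
Reagents that add atoms: water, O
Why: Vilsmeier–Haack acylation, in which chloroiminium ion 16 attacks the only free α-position (C3) of the 1,2-dialkylpyrrole and mild hydrolysis of 17 releases the ketone, the hindered pyridine taking up HCl so that the acetal and silyl ether survive.

Step 12
Reactants: 18 methyl (2S)-4-[(9S)-9-[(3R,4R)-4-[(tert-butyldimethylsilyl)oxy]-5,5-dimethoxypentan-3-yl]-6,7,8,9-tetrahydro-5H-pyrrolo[1,2-a]azepin-3-yl]-2-methyl-4-oxobutanoate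
Product: 19 methyl (2S)-4-[(9S)-9-[(2R,3R)-2-[(tert-butyldimethylsilyl)oxy]-1-oxopentan-3-yl]-6,7,8,9-tetrahydro-5H-pyrrolo[1,2-a]azepin-3-yl]-2-methyl-4-oxobutanoate
Conditions: CF3CO2H–H2O (9:1), CH2Cl2, 0 °C; used at once
Reagents that add atoms: water, O
Why: Acid-catalysed acetal hydrolysis, carried out only after acylation so that the now electron-poor pyrrole does not condense with the C12 aldehyde, and brief enough for the secondary silyl ether to survive.

Step 13
Reactants: 19 methyl (2S)-4-[(9S)-9-[(2R,3R)-2-[(tert-butyldimethylsilyl)oxy]-1-oxopentan-3-yl]-6,7,8,9-tetrahydro-5H-pyrrolo[1,2-a]azepin-3-yl]-2-methyl-4-oxobutanoate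
Product: 20 ethyl (2Z,4R,5R)-4-[(tert-butyldimethylsilyl)oxy]-5-[(9S)-3-[(3S)-4-methoxy-3-methyl-4-oxobutanoyl]-6,7,8,9-tetrahydro-5H-pyrrolo[1,2-a]azepin-9-yl]-2-methylhept-2-enoate
Conditions: CH3CH(CO2Et)P(O)(OCH2CF3)2, KN(SiMe3)2, 18-crown-6, THF, −78 °C
Reagents that add atoms: ethyl 2-[bis(2,2,2-trifluoroethoxy)phosphoryl]propanoate, CCOC(=O)C(C)P(=O)(OCC(F)(F)F)OCC(F)(F)F
Why: Still–Gennari variant of the Horner–Wadsworth–Emmons olefination, whose electron-poor phosphonate eliminates under kinetic control to the Z-enoate with the ester cis to C11, while the deactivated aryl ketone does not compete with the aldehyde.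

Step 14
Reactants: 20 ethyl (2Z,4R,5R)-4-[(tert-butyldimethylsilyl)oxy]-5-[(9S)-3-[(3S)-4-methoxy-3-methyl-4-oxobutanoyl]-6,7,8,9-tetrahydro-5H-pyrrolo[1,2-a]azepin-9-yl]-2-methylhept-2-enoate
Product: 22 methyl (2S)-2-methyl-4-[(9S)-9-[(1R)-1-[(2R)-4-methyl-5-oxo-2,5-dihydrofuran-2-yl]propyl]-6,7,8,9-tetrahydro-5H-pyrrolo[1,2-a]azepin-3-yl]-4-oxobutanoate, via hydroxy enoate 21 (not isolated)
Conditions: 48% aq. HF, MeCN, 0 °C → rt
Reagents that add atoms: none
Why: Desilylation frees the C11 hydroxyl next to the Z-ester, and lactonisation (intramolecular transesterification) closes the α-methylbutenolide without touching the C11–O bond.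

Step 15
Reactants: 22 methyl (2S)-2-methyl-4-[(9S)-9-[(1R)-1-[(2R)-4-methyl-5-oxo-2,5-dihydrofuran-2-yl]propyl]-6,7,8,9-tetrahydro-5H-pyrrolo[1,2-a]azepin-3-yl]-4-oxobutanoate
Product: 23 tetracyclic keto ester (rings A to D closed; 9S,10R,11R,12S,13S,20S; C18 ketone and C21 methyl ester open)
Conditions: Sc(OTf)3 (1.0 equiv), (CH2Cl)2, 60 °C; aq. NaHCO3
Reagents that add atoms: none
Why: Sc(OTf)3 binds the lactone carbonyl, pyrrole C1 attacks the activated C12, the Wheland intermediate loses its proton and the scandium enolate is protonated at C13; this is a Friedel–Crafts conjugate addition, closest to the Lewis-acid-promoted Michael additions of pyrroles to enones, unsaturated lactones and tethered unsaturated esters. Ring C closes 6-exo-trig through C9a–C9–C10–C11, and lactone D passes from butenolide to its saturated form. C12 is set by the tether, since C10 stands on the γ-carbon C11 and can bring C1 only to its own face of the flat butenolide, so H11 and H12 should end up cis (12S). C13 is set by kinetic protonation of the enolate from the convex face, away from the new C1–C12 bond, which should leave the methyl group on the concave face (13S). The step needs site selectivity on the pyrrole, and the C3 acyl group secures it: it blocks the reactive α-position and directs substitution to C1, the only carbon that can reach C12 through a six-membered ring. The same acyl group keeps the pyrrole from being degraded by the acid, which is why lactone E is made afterwards.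

Step 16
Reactants: 23 tetracyclic keto ester (rings A to D closed; 9S,10R,11R,12S,13S,20S; C18 ketone and C21 methyl ester open)
Product: 25 Epibisdehydroneotuberostemonine J, via hydroxy ester 24 (not isolated)
Conditions: (S)-2-methyl-CBS-oxazaborolidine (1.0 equiv), catecholborane, toluene, −40 °C; MeOH, aq. NaHCO3; then 2-hydroxypyridine (10 mol%), toluene, 60 °C
Reagents that add atoms: none
Why: Corey–Bakshi–Shibata reduction, in which the pyrrolyl group acts as the large and the CH2 chain as the small substituent so that the (S)-oxazaborolidine should give the 18R carbinol, which closes lactone E onto the C21 ester by neutral transesterification that spares both the acid-labile pyrrolylic C–O bond and the base-sensitive C13 centre.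

**Compound list**

1 | pyrrole | c1cc[nH]c1 | starting material
2 | 1-(prop-2-en-1-yl)-1H-pyrrole | C=CCn1cccc1 | intermediate
3 | butanal | CCCC=O | starting material
4 | 2,2-dimethoxyacetaldehyde | COC(OC)C=O | starting material
5 | (2S,3R)-2-ethyl-3-hydroxy-4,4-dimethoxybutanal | CC[C@H](C=O)[C@@H](O)C(OC)OC | intermediate
6 | (2E,4R,5R)-4-ethyl-5-hydroxy-6,6-dimethoxyhex-2-enal | CC[C@H](/C=C/C=O)[C@@H](O)C(OC)OC | intermediate
7 | (2E,4R,5R)-5-[(tert-butyldimethylsilyl)oxy]-4-ethyl-6,6-dimethoxyhex-2-enal | CC[C@H](/C=C/C=O)[C@@H](O[Si](C)(C)C(C)(C)C)C(OC)OC | intermediate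
8 | (3S,4R,5R)-5-[(tert-butyldimethylsilyl)oxy]-4-ethyl-6,6-dimethoxy-3-[1-(prop-2-en-1-yl)-1H-pyrrol-2-yl]hexanal | CC[C@H]([C@H](CC=O)c1cccn1CC=C)[C@@H](O[Si](C)(C)C(C)(C)C)C(OC)OC | intermediate
9 | 2-[(4S,5R,6R)-6-[(tert-butyldimethylsilyl)oxy]-5-ethyl-7,7-dimethoxyhept-1-en-4-yl]-1-(prop-2-en-1-yl)-1H-pyrrole | CC[C@H]([C@H](CC=C)c1cccn1CC=C)[C@@H](O[Si](C)(C)C(C)(C)C)C(OC)OC | intermediate
10 | (9S)-9-[(3R,4R)-4-[(tert-butyldimethylsilyl)oxy]-5,5-dimethoxypentan-3-yl]-8,9-dihydro-5H-pyrrolo[1,2-a]azepine | CC[C@H]([C@@H]1CC=CCn2cccc12)[C@@H](O[Si](C)(C)C(C)(C)C)C(OC)OC | intermediate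
11 | (9S)-9-[(3R,4R)-4-[(tert-butyldimethylsilyl)oxy]-5,5-dimethoxypentan-3-yl]-6,7,8,9-tetrahydro-5H-pyrrolo[1,2-a]azepine | CC[C@H]([C@@H]1CCCCn2cccc12)[C@@H](O[Si](C)(C)C(C)(C)C)C(OC)OC | intermediate
12 | (S)-2-methylsuccinic acid | C[C@@H](CC(=O)O)C(=O)O | starting material
13 | (S)-3-methyldihydrofuran-2,5-dione | C[C@H]1CC(=O)OC1=O | intermediate
14 | (S)-4-(dimethylamino)-2-methyl-4-oxobutanoic acid | C[C@@H](CC(=O)N(C)C)C(=O)O | intermediate
15 | methyl (S)-4-(dimethylamino)-2-methyl-4-oxobutanoate | C[C@@H](CC(=O)N(C)C)C(=O)OC | intermediate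
16 | [(3S)-1-chloro-4-methoxy-3-methyl-4-oxobutylidene]dimethylammonium dichlorophosphate | COC(=O)[C@@H](C)CC(Cl)=[N+](C)C.[O-]P(=O)(Cl)Cl | intermediate
17 | C3 ketiminium chloride of 18 (C18=N+Me2 in place of C18=O) | CC[C@H]([C@@H]1CCCCn2c(C(=[N+](C)C)C[C@H](C)C(=O)OC)ccc12)[C@@H](O[Si](C)(C)C(C)(C)C)C(OC)OC.[Cl-] | intermediate
18 | methyl (2S)-4-[(9S)-9-[(3R,4R)-4-[(tert-butyldimethylsilyl)oxy]-5,5-dimethoxypentan-3-yl]-6,7,8,9-tetrahydro-5H-pyrrolo[1,2-a]azepin-3-yl]-2-methyl-4-oxobutanoate | CC[C@H]([C@@H]1CCCCn2c(C(=O)C[C@H](C)C(=O)OC)ccc12)[C@@H](O[Si](C)(C)C(C)(C)C)C(OC)OC | intermediate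
19 | methyl (2S)-4-[(9S)-9-[(2R,3R)-2-[(tert-butyldimethylsilyl)oxy]-1-oxopentan-3-yl]-6,7,8,9-tetrahydro-5H-pyrrolo[1,2-a]azepin-3-yl]-2-methyl-4-oxobutanoate | CC[C@H]([C@@H]1CCCCn2c(C(=O)C[C@H](C)C(=O)OC)ccc12)[C@@H](O[Si](C)(C)C(C)(C)C)C=O | intermediate
20 | ethyl (2Z,4R,5R)-4-[(tert-butyldimethylsilyl)oxy]-5-[(9S)-3-[(3S)-4-methoxy-3-methyl-4-oxobutanoyl]-6,7,8,9-tetrahydro-5H-pyrrolo[1,2-a]azepin-9-yl]-2-methylhept-2-enoate | CC[C@H]([C@@H]1CCCCn2c(C(=O)C[C@H](C)C(=O)OC)ccc12)[C@@H](O[Si](C)(C)C(C)(C)C)/C=C(/C)C(=O)OCC | intermediate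
21 | ethyl (2Z,4R,5R)-4-hydroxy-5-[(9S)-3-[(3S)-4-methoxy-3-methyl-4-oxobutanoyl]-6,7,8,9-tetrahydro-5H-pyrrolo[1,2-a]azepin-9-yl]-2-methylhept-2-enoate | CC[C@H]([C@@H]1CCCCn2c(C(=O)C[C@H](C)C(=O)OC)ccc12)[C@@H](O)/C=C(/C)C(=O)OCC | intermediate
22 | methyl (2S)-2-methyl-4-[(9S)-9-[(1R)-1-[(2R)-4-methyl-5-oxo-2,5-dihydrofuran-2-yl]propyl]-6,7,8,9-tetrahydro-5H-pyrrolo[1,2-a]azepin-3-yl]-4-oxobutanoate (key-step precursor) | CC[C@@H]([C@H]1OC(=O)C(C)=C1)[C@@H]1CCCCn2c1ccc2C(=O)C[C@H](C)C(=O)OC | intermediate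
23 | tetracyclic keto ester, rings A to D closed (9S,10R,11R,12S,13S,20S), C18 ketone and C21 methyl ester open (key-step product) | CC[C@H]1[C@H]2OC(=O)[C@@H](C)[C@H]2c2cc(C(=O)C[C@H](C)C(=O)OC)n3c2[C@H]1CCCC3 | intermediate
24 | (18R)-hydroxy ester of 23 | CC[C@H]1[C@H]2OC(=O)[C@@H](C)[C@H]2c2cc([C@H](O)C[C@H](C)C(=O)OC)n3c2[C@H]1CCCC3 | intermediate
25 | Epibisdehydroneotuberostemonine J (9S,10R,11R,12S,13S,18R,20S) | CC[C@H]1[C@H]2OC(=O)[C@@H](C)[C@H]2c2cc([C@H]3C[C@H](C)C(=O)O3)n3c2[C@H]1CCCC3 | target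

**Step count and risks**

Total step count: 16. Longest linear sequence: 12 steps (steps 2 to 7 and 11 to 16, from butanal); the precursor 22 is reached in 10 linear steps.

Steps most likely to fail:

1. Step 15. The acyl group that protects the pyrrole also lowers the nucleophilicity of C1, and the α-methylbutenolide is a weak acceptor, so the ring closure may stall; if forcing is needed, enolisation under Lewis acid could erode the kinetically set C13 centre. The fallback abandons the polar closure for a radical one. It sets out from 22, which is brominated at C1, the position that a 2-acylpyrrole offers to electrophiles, with N-bromosuccinimide in THF at −78 °C to give the C1 bromide F1. Treatment of F1 with Bu3SnH and azobisisobutyronitrile in benzene at 80 °C under slow addition should generate the C1 radical, which closes 6-exo onto C12 on the face dictated by the tether; the C13 radical then takes hydrogen from the stannane on the convex face. The fallback comes back to the route at 23.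

2. Step 4. The iminium ion of 7 can be deprotonated at C10 to a dienamine, which would scramble that centre; the branched β-substituent may slow the addition, and catalyst and substrate may be mismatched, lowering the facial selectivity at C9. The fallback replaces iminium activation by chelating Lewis-acid activation, which cannot reach C10. It sets out from 5, which is olefinated with 1-(1-methylimidazol-2-yl)-2-(triphenylphosphoranylidene)ethanone to the unsaturated acyl imidazole F2 and silylated as in step 3 to its silyl ether F3. Friedel–Crafts alkylation of 2 with F3 under Sc(OTf)3 and a chiral 2,6-bis(oxazolinyl)pyridine ligand, the ligand enantiomer being chosen for 9S, should give the adduct F4. N-Methylation with methyl triflate gives the acyl imidazolium salt F5, methanolysis with DBU in MeOH gives the methyl ester F6, and i-Bu2AlH at −78 °C reduces F6 to the aldehyde. The fallback comes back to the route at 8.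

3. Step 16. The ketone is a vinylogous amide and may be reduced slowly; the boron-bound pyrrolylic carbinol may ionise and be reduced further or lose its configuration; and the existing stereocentres may oppose the catalyst. The fallback gives up reagent control and relies on separation. It sets out from 23, which is reduced with NaBH4 and CeCl3·7H2O in MeOH at −40 °C to the carbinols F7 as a mixture at C18. Lactonisation as in step 16 gives 25 together with its C18 epimer F8, and the two lactones are separated by chromatography on neutral alumina. The epimer F8 can be returned to a mixture of both lactones by brief treatment with a catalytic amount of CF3CO2H in CH2Cl2 at 0 °C, through ionisation to the azafulvenium ion and re-closure, and separated again. The fallback comes back to the route at 25.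

Further compounds
F1 | step 15 | C1 bromide of 22 | CC[C@@H]([C@H]1OC(=O)C(C)=C1)[C@@H]1CCCCn2c1c(Br)cc2C(=O)C[C@H](C)C(=O)OC
F2 | step 4 | (2E,4R,5R)-4-ethyl-5-hydroxy-6,6-dimethoxy-1-(1-methyl-1H-imidazol-2-yl)hex-2-en-1-one | CC[C@H](/C=C/C(=O)c1nccn1C)[C@@H](O)C(OC)OC
F3 | step 4 | (2E,4R,5R)-5-[(tert-butyldimethylsilyl)oxy]-4-ethyl-6,6-dimethoxy-1-(1-methyl-1H-imidazol-2-yl)hex-2-en-1-one | CC[C@H](/C=C/C(=O)c1nccn1C)[C@@H](O[Si](C)(C)C(C)(C)C)C(OC)OC
F4 | step 4 | (3S,4R,5R)-5-[(tert-butyldimethylsilyl)oxy]-4-ethyl-6,6-dimethoxy-1-(1-methyl-1H-imidazol-2-yl)-3-[1-(prop-2-en-1-yl)-1H-pyrrol-2-yl]hexan-1-one | CC[C@H]([C@H](CC(=O)c1nccn1C)c1cccn1CC=C)[C@@H](O[Si](C)(C)C(C)(C)C)C(OC)OC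
F5 | step 4 | 1,3-dimethylimidazolium triflate of F4 (acyl imidazolium salt, not isolated) | CC[C@H]([C@H](CC(=O)c1n(C)cc[n+]1C)c1cccn1CC=C)[C@@H](O[Si](C)(C)C(C)(C)C)C(OC)OC.[O-]S(=O)(=O)C(F)(F)F
F6 | step 4 | methyl (3S,4R,5R)-5-[(tert-butyldimethylsilyl)oxy]-4-ethyl-6,6-dimethoxy-3-[1-(prop-2-en-1-yl)-1H-pyrrol-2-yl]hexanoate | CC[C@H]([C@H](CC(=O)OC)c1cccn1CC=C)[C@@H](O[Si](C)(C)C(C)(C)C)C(OC)OC
F7 | step 16 | hydroxy ester of 23 as a mixture of C18 epimers | CC[C@H]1[C@H]2OC(=O)[C@@H](C)[C@H]2c2cc(C(O)C[C@H](C)C(=O)OC)n3c2[C@H]1CCCC3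
F8 | step 16 | C18 epimer of 25 (18S lactone) | CC[C@H]1[C@H]2OC(=O)[C@@H](C)[C@H]2c2cc([C@@H]3C[C@H](C)C(=O)O3)n3c2[C@H]1CCCC3
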